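(The readings are simulated with made-up constants; the scatter is artificial.)

The amounts frame the matter: green and teal each hold 0.050 M of each substrate, green with 1.0 mM of precatalyst and teal with 0.60 mM, and what counts is how far the two substrates part in 2.0 d.

| flask | left-handed substrate | right-handed substrate | gas | precatalyst | remark | time |
|---|---|---|---|---|---|---|
| Monday's | 0.050 M | 0.050 M | 7.6 mM (held) | 0.89 mM | run made earlier |  |
| Wednesday's | 0.050 M | 0.050 M | 7.6 mM (held) | 1.1 mM | run made earlier |  |
| green | 0.050 M | 0.050 M | 7.6 mM (held) | 1.0 mM |  | 2.0 d |
| teal | 0.050 M | 0.050 M | 7.6 mM (held) | 0.60 mM |  | 2.0 d |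

| run | time / h | right-handed substrate / % | left-handed substrate / % | left-handed product / % |
|---|---|---|---|---|
| Monday's | 4.00 | 50 | 47 | 0 |
| Monday's | 6.00 | 47 | 46 | 3 |
| Monday's | 8.00 | 48 | 44 | 8 |
| Monday's | 15.0 | 50 | 44 | 7 |
| Monday's | 20.0 | 48 | 39 | 9 |
| Monday's | 30.0 | 48 | 33 | 15 |
| Monday's | 50.0 | 43 | 24 | 21 |
| Wednesday's | 2.50 | 51 | 46 | 0 |
| Wednesday's | 8.00 | 52 | 45 | 8 |
| Wednesday's | 15.0 | 46 | 38 | 13 |
| Wednesday's | 20.0 | 47 | 34 | 14 |
| Wednesday's | 30.0 | 49 | 32 | 15 |
| Wednesday's | 40.0 | 45 | 21 | 20 |
| Wednesday's | 50.0 | 45 | 15 | 19 |

(readings scatter by 2 percentage points)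

- the winner by excess of right-handed substrate over left-handed substrate among what is left of the two; "neither" if no more than 2 percentage points parts them (green / teal / neither)
- excess of right-handed substrate over left-handed substrate among what is left of the two at the end, green
- excess of right-handed substrate over left-handed substrate among what is left of the two at the end, teal

- free catalyst is single-handed; left-handed substrate and right-handed substrate are mirror images of each other, charged as a racemate, each of them at the stated concentration
- at the start none of the gas is in solution
- an excess is the difference of the two amounts in percent of their sum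
- an excess is below zero if the other one leads

Which substrate moves? After 50.0 h on Wednesday the left-handed substrate reads 15% and the right-handed one 45%, so the right-handed loss is a small correction, and the excess is the ratio of the two, less one, over that ratio plus one.

How does the logarithm of that ratio go with catalyst? Wednesday's charge is 1.24 times Monday's, yet Wednesday's logarithm is 1.14 times Monday's at 30.0 h and 1.88 times at 50.0 h. With a scatter of 2 percentage points on readings this low, the two runs do not choose a power, so this reckoning takes the first power.

The quantity to carry is then the splitting constant of this kinetic resolution, the logarithm of the substrate ratio per unit of catalyst charged and per unit of time; pooled over the last readings of both runs it reads 16.9 L mol⁻¹ h⁻¹. Over 2.0 d this gives logarithms of 0.811 for green and 0.487 for teal, hence excesses of 38.5% and 23.9%.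

The forecast names green, with 40% for green and 14% for teal, on the ground that the runs suggest “roughly second order in catalyst”; this reckoning stands lower on green and higher on teal.

The flask gives green, with 45.2% for green and 26.3% for teal.

    gas ⇌ coupling partner, rate k1*(csat - [coupling partner]) (kL = 2.10 h⁻¹)
    coupling partner + catalyst intermediate A → free catalyst + left-handed product (k = 220 L mol⁻¹ h⁻¹)
    coupling partner + precatalyst → free catalyst + spent reagent (k = 57.0 L mol⁻¹ h⁻¹)
    left-handed product ⇌ right-handed product (k = 0.0480 h⁻¹)
    free catalyst + right-handed substrate ⇌ catalyst intermediate B (K = 8.40 L mol⁻¹, k = 10000 L mol⁻¹ h⁻¹)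
    free catalyst + left-handed substrate ⇌ catalyst intermediate A (K = 39.0 L mol⁻¹, k = 4900 L mol⁻¹ h⁻¹)
    coupling partner + catalyst intermediate B → free catalyst + right-handed product (k = 93.0 L mol⁻¹ h⁻¹)

Teal trails green because of its smaller charge of precatalyst: with that difference in precatalyst taken away, teal's 26.3% becomes 45.2%. Taken from these results, the logarithms are 0.974 for green and 0.539 for teal, a factor of 1.81 for a catalyst ratio of 1.67, whose square is 2.78; the splitting constant comes to 20.3 L mol⁻¹ h⁻¹ in green and 18.7 L mol⁻¹ h⁻¹ in teal.

For a flask like teal with 3.6 × 10⁻⁴ M of precatalyst, read at the same time, the carried 16.9 L mol⁻¹ h⁻¹ gives a logarithm of 0.292 and an excess of 14.5%; the computed flask gives 15.3%.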